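Assumptions: the target SMILES decodes as the (2S,3R)-trans isomer with an E acrylic acid (C20H20O7). The sense of induction in Step 5 is assigned by analogy, from memory of reported cases where (S)-configured phthaloyl-amino-acid Rh(II) catalysts give (2R,3S)-cis esters. The (R)-catalyst is therefore used; if this substrate responds the other way, swap the catalyst antipode.

## Retrosynthetic overview
1. Target 13 comes from MOM/t-Bu-protected trans alcohol 12 by global acidolysis, and 12 comes from trans-3-carboxylate 11 by chemoselective ester reduction.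
2. 11 comes from cis ester 10 by C3 epimerisation. 10 comes from aryldiazoacetate 9 by enantioselective Rh(II)-carbenoid 1,5-C–H insertion, which makes the C2–C3 bond.
3. The dihydrofuran is the only ring formed in the route; both benzene rings are purchased.
4. 9 comes from aryl iodide 7 by Pd-catalysed arylation of ethyl diazoacetate. 7 comes from iodoferulate 3 and benzylic alcohol 6 by Mitsunobu C–O coupling.
5. 3 comes from 5-iodovanillin by Wittig olefination, and 6 comes from vanillyl alcohol by phenol-selective MOM protection.

## Route

**Step 1**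
Reactants: 1, 5-iodovanillin (4-hydroxy-3-iodo-5-methoxybenzaldehyde); 2, tert-butyl (triphenylphosphoranylidene)acetate
Product: 3, tert-butyl (E)-3-(4-hydroxy-3-iodo-5-methoxyphenyl)prop-2-enoate
Conditions: 2 (1.5 equiv), toluene, 90 °C, 12 h
Reagents that add atoms: 2, CC(C)(C)OC(=O)C=P(c1ccccc1)(c1ccccc1)c1ccccc1
Why: Wittig olefination with an ester-stabilised ylide is strongly E-selective and tolerates the free phenol and the aryl iodide, and the t-Bu ester is chosen to survive the later alkoxide and borohydride steps.

**Step 2**
Reactants: 4, vanillyl alcohol; 5, chloromethyl methyl ether (MOMCl)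
Product: 6, [3-methoxy-4-(methoxymethoxy)phenyl]methanol
Conditions: MOMCl (1.05 equiv), K2CO3, acetone, 0 °C to rt
Reagents that add atoms: MOMCl, COCCl
Why: In this Williamson-type O-alkylation K2CO3 ionises only the phenol, so the phenoxide is capped in preference to the neutral benzylic alcohol.

**Step 3**
Reactants: 3; 6
Product: 7, tert-butyl (E)-3-[3-iodo-5-methoxy-4-{[3-methoxy-4-(methoxymethoxy)phenyl]methoxy}phenyl]prop-2-enoate
Conditions: PPh3, DIAD, THF, 0 °C to rt
Reagents that add atoms: none
Why: Mitsunobu etherification joins the acidic 2,6-disubstituted phenol to a primary benzylic alcohol under neutral conditions, which avoids the unstable p-alkoxybenzyl halide.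

**Step 4**
Reactants: 7; 8, ethyl diazoacetate
Product: 9, ethyl 2-diazo-2-aryl acetate, where aryl is 5-[(E)-2-(tert-butoxycarbonyl)vinyl]-3-methoxy-2-{[3-methoxy-4-(methoxymethoxy)phenyl]methoxy}phenyl
Conditions: Pd(PPh3)4 (5 mol %), Ag2CO3 (0.5 equiv), Et3N, toluene, rt
Reagents that add atoms: ethyl diazoacetate, CCOC(=O)C=[N+]=[N-]
Why: Pd(0)-catalysed cross-coupling of an aryl iodide with the diazo C–H retains the N2 group, and at rt the β-substituted cinnamate undergoes neither Heck reaction nor dipolar cycloaddition.

**Step 5**
Reactants: 9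
Product: 10, ethyl (2S,3R)-cis-5-[(E)-3-tert-butoxy-3-oxoprop-1-enyl]-7-methoxy-2-[3-methoxy-4-(methoxymethoxy)phenyl]-2,3-dihydrobenzofuran-3-carboxylate
Conditions: Rh2(R-PTTL)4 (1–2 mol %), toluene (0.02 M), −60 °C
Reagents that add atoms: none (loss of N2)
Why: In this enantioselective intramolecular Rh(II) donor/acceptor-carbenoid 1,5-C–H insertion the chiral catalyst selects one enantiotopic ArCH2–O hydrogen, which sets C2 as S and gives the kinetic cis ester (about 85–94% ee expected by analogy), while the electron-poor alkene and MOM group do not compete.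

**Step 6**
Reactants: 10
Product: 11, ethyl (2S,3S)-trans-5-[(E)-3-tert-butoxy-3-oxoprop-1-enyl]-7-methoxy-2-[3-methoxy-4-(methoxymethoxy)phenyl]-2,3-dihydrobenzofuran-3-carboxylate
Conditions: NaOEt (0.5 equiv), EtOH/THF, 0 °C to rt, AcOH quench; recrystallise to ≥99% ee
Reagents that add atoms: none
Why: Thermodynamic epimerisation through the ester enolate inverts only C3 to the favoured trans isomer, because C2 cannot ionise while the ring-A phenol is MOM-protected, and the matched alkoxide avoids transesterification.

**Step 7**
Reactants: 11
Product: 12, tert-butyl (E)-3-{(2S,3R)-3-(hydroxymethyl)-7-methoxy-2-[3-methoxy-4-(methoxymethoxy)phenyl]-2,3-dihydrobenzofuran-5-yl}prop-2-enoate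
Conditions: LiBH4 (3 equiv), THF, MeOH (1 equiv), 0 °C to rt
Reagents that add atoms: none
Why: Chemoselective borohydride reduction takes the saturated ethyl ester to CH2OH and leaves the hindered, conjugated t-Bu cinnamate, with no change in geometry at C3 (the descriptor changes from S to R only through CIP priorities).

**Step 8**
Reactants: 12
Product: 13, (E)-3-[(2S,3R)-2-(4-hydroxy-3-methoxyphenyl)-3-(hydroxymethyl)-7-methoxy-2,3-dihydrobenzofuran-5-yl]prop-2-enoic acid (target)
Conditions: TFA/CH2Cl2 (1:3), H2O (5 equiv), 0 °C to rt; brief aq NaHCO3/MeOH wash to cleave any trifluoroacetate, then acidify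
Reagents that add atoms: none
Why: Acidolysis removes the t-Bu ester (as isobutene) and the aryl MOM acetal in one operation, and any reversible C2–O ionisation can only return to the favoured trans ring because C3 is now fixed.

## Compound list
1 | 5-iodovanillin | COc1cc(C=O)cc(I)c1O | starting material
2 | tert-butyl (triphenylphosphoranylidene)acetate | CC(C)(C)OC(=O)C=P(c1ccccc1)(c1ccccc1)c1ccccc1 | starting material
3 | tert-butyl (E)-5-iodoferulate | COc1cc(/C=C/C(=O)OC(C)(C)C)cc(I)c1O | intermediate
4 | vanillyl alcohol | COc1cc(CO)ccc1O | starting material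
5 | chloromethyl methyl ether | COCCl | starting material
6 | [3-methoxy-4-(methoxymethoxy)phenyl]methanol | COCOc1ccc(CO)cc1OC | intermediate
7 | iodoaryl benzyl ether | COCOc1ccc(COc2c(I)cc(/C=C/C(=O)OC(C)(C)C)cc2OC)cc1OC | intermediate
8 | ethyl diazoacetate | CCOC(=O)C=[N+]=[N-] | starting material
9 | aryldiazoacetate | COCOc1ccc(COc2c(OC)cc(/C=C/C(=O)OC(C)(C)C)cc2C(=[N+]=[N-])C(=O)OCC)cc1OC | intermediate
10 | (2S,3R)-cis ester | COCOc1ccc([C@H]2Oc3c(OC)cc(/C=C/C(=O)OC(C)(C)C)cc3[C@H]2C(=O)OCC)cc1OC | intermediate
11 | (2S,3S)-trans ester | COCOc1ccc([C@H]2Oc3c(OC)cc(/C=C/C(=O)OC(C)(C)C)cc3[C@@H]2C(=O)OCC)cc1OC | intermediate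
12 | (2S,3R)-trans alcohol | COCOc1ccc([C@H]2Oc3c(OC)cc(/C=C/C(=O)OC(C)(C)C)cc3[C@@H]2CO)cc1OC | intermediate
13 | target acid, (2S,3R), E | COc1cc([C@H]2Oc3c(OC)cc(/C=C/C(=O)O)cc3[C@@H]2CO)ccc1O | target

## Summary
Total steps: 8. Longest linear sequence: 7 (1→3→7→9→10→11→12→13, and equally from 4 via 6).

Steps most likely to fail:
1. **Step 5.** The ee and cis selectivity on this 2,6-disubstituted aryl ether are untested. Fallback: drop carbenoid chemistry and use an Evans syn-aldol between the corresponding arylacetyl oxazolidinone and MOM-vanillin. The auxiliary antipode is chosen to set C3. LiBH4 cleavage and acid-mediated quinone-methide-type ring closure then set C2 trans under thermodynamic control.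
2. **Step 4.** The aryl iodide is electron-rich and ortho-alkoxy substituted, which may slow the coupling with ethyl diazoacetate. Fallback: build the diazo group in two stages. Pd-catalysed Reformatsky/Negishi α-arylation with BrZnCH2CO2Et gives the arylacetate, and Regitz diazo transfer (p-ABSA, DBU) then gives 9.
3. **Step 7.** The ethyl ester must be reduced selectively in the presence of the t-Bu cinnamate. Fallback: replace ring B with 4-bromo-2-iodo-6-methoxyphenol (from 4-bromoguaiacol by iodination), so only one ester is present at the reduction stage (LiAlH4). The acrylic acid is then installed last by a Heck reaction on the 5-bromide, which also removes the need to cleave a t-Bu ester.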